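**Retrosynthetic overview**
- The target is reached from its 5,7-bis-silyl ether by a final buffered desilylation; C2 is the only stereocentre.
- Ring C is closed last through the C2–C3 bond: an enantioselective 1,6 C–H insertion of a rhodium α-keto carbene (C3 as an electrophilic, enolonium-type carbon) into the benzylic ether CH2.
- The α-diazoketone comes from the aryl methyl ketone by diazo transfer; the ketone comes from Mitsunobu etherification of bis-silyl phloroacetophenone with the ring B benzylic alcohol.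
- The ring B alcohol comes from 4-hydroxybenzaldehyde: ortho C-prenylation, propargyl ether formation, Claisen/electrocyclisation to the dimethylpyran ring, then reduction.
- Ring order: rings A and B are bought; the pyran ring on ring B is made first; ring C is made last by the C–C bond.

Assumption: the target is the (2S)-flavanone exactly as written.
Assumption: the sense of induction in step 8 cannot be predicted with confidence; a pilot run settles which enantiomer of Rh2(PTTL)4 gives the 2S series.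

**Step 1**
Reactants: 1 4-hydroxybenzaldehyde; 2 1-bromo-3-methylbut-2-ene (prenyl bromide)
Product: 3 4-hydroxy-3-(3-methylbut-2-en-1-yl)benzaldehyde
Conditions: KOH (10% aq.), rt, 24 h
Reagents that add atoms: none
Why: Ortho C-alkylation of the phenoxide in water, where the solvated oxygen is shielded and the ring carbon attacks the allylic bromide; the modest yield (about 25–35%) is accepted for a one-step entry from two commodity chemicals.

**Step 2**
Reactants: 3 4-hydroxy-3-(3-methylbut-2-en-1-yl)benzaldehyde; 4 3-chloro-3-methylbut-1-yne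
Product: 5 3-(3-methylbut-2-en-1-yl)-4-[(2-methylbut-3-yn-2-yl)oxy]benzaldehyde
Conditions: K2CO3, KI (cat.), CuI (cat.), acetone, 60 °C
Reagents that add atoms: none
Why: Copper-assisted O-propargylation of the phenoxide by the tertiary propargylic chloride (Williamson-type ether synthesis), the standard entry to 1,1-dimethylpropargyl aryl ethers.

**Step 3**
Reactants: 5 3-(3-methylbut-2-en-1-yl)-4-[(2-methylbut-3-yn-2-yl)oxy]benzaldehyde
Product: 7 2,2-dimethyl-8-(3-methylbut-2-en-1-yl)-2H-chromene-6-carbaldehyde, via allenyl phenol 6 (not isolated)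
Conditions: PhNEt2, 180 °C, 3 h
Reagents that add atoms: none
Why: Aromatic propargyl Claisen rearrangement to the only free ortho position gives allenyl phenol 6, which closes to the 2,2-dimethylchromene by 1,5-hydrogen shift and oxa-6π electrocyclisation.

**Step 4**
Reactants: 7 2,2-dimethyl-8-(3-methylbut-2-en-1-yl)-2H-chromene-6-carbaldehyde
Product: 8 [2,2-dimethyl-8-(3-methylbut-2-en-1-yl)-2H-chromen-6-yl]methanol
Conditions: NaBH4, MeOH, 0 °C
Reagents that add atoms: none
Why: Chemoselective borohydride reduction of the aldehyde; the prenyl and chromene alkenes are untouched.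

**Step 5**
Reactants: 9 1-(2,4,6-trihydroxyphenyl)ethan-1-one (phloroacetophenone)
Product: 10 1-[2-hydroxy-4,6-bis(triisopropylsilyloxy)phenyl]ethan-1-one
Conditions: TIPSCl (2.2 equiv), imidazole, DMAP (cat.), DMF, 0 °C to rt
Reagents that add atoms: chlorotri(propan-2-yl)silane, TIPSCl (CC(C)[Si](Cl)(C(C)C)C(C)C)
Why: Selective silyl protection: the 4-OH and one ortho OH are silylated, while the remaining ortho OH is hydrogen-bonded to the ketone and stays free.

**Step 6**
Reactants: 10 1-[2-hydroxy-4,6-bis(triisopropylsilyloxy)phenyl]ethan-1-one; 8 [2,2-dimethyl-8-(3-methylbut-2-en-1-yl)-2H-chromen-6-yl]methanol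
Product: 11 1-[2-{[2,2-dimethyl-8-(3-methylbut-2-en-1-yl)-2H-chromen-6-yl]methoxy}-4,6-bis(triisopropylsilyloxy)phenyl]ethan-1-one
Conditions: PPh3, DIAD, THF, 0 °C to rt
Reagents that add atoms: none
Why: Mitsunobu etherification of the chelated phenol with the primary benzylic alcohol under neutral conditions, which spares the silyl ethers, the chromene and the prenyl group.

**Step 7**
Reactants: 11 1-[2-{[2,2-dimethyl-8-(3-methylbut-2-en-1-yl)-2H-chromen-6-yl]methoxy}-4,6-bis(triisopropylsilyloxy)phenyl]ethan-1-one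
Product: 13 2-diazo-1-[2-{[2,2-dimethyl-8-(3-methylbut-2-en-1-yl)-2H-chromen-6-yl]methoxy}-4,6-bis(triisopropylsilyloxy)phenyl]ethan-1-one, via trifluoroacetyl diketone 12 (not isolated)
Conditions: LiHMDS, THF, −78 °C; CF3CO2CH2CF3, −78 °C, 10 min; cold 5% aq. HCl quench; then 4-acetamidobenzenesulfonyl azide, Et3N, H2O (1 equiv), MeCN, rt
Reagents that add atoms: 4-acetamidobenzenesulfonyl azide (CC(=O)Nc1ccc(cc1)S(=O)(=O)N=[N+]=[N-]) gives the two diazo nitrogens of 13; 2,2,2-trifluoroethyl trifluoroacetate (O=C(OCC(F)(F)F)C(F)(F)F) gives the trifluoroacetyl group carried only by 12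
Why: Detrifluoroacetylative diazo transfer (Regitz type, Danheiser variant): the methyl ketone enolate is C-trifluoroacetylated at −78 °C to the activated diketone 12, which takes the diazo group from the sulfonyl azide and loses the trifluoroacetyl group as the N-acyl sulfonamide.

**Step 8**
Reactants: 13 2-diazo-1-[2-{[2,2-dimethyl-8-(3-methylbut-2-en-1-yl)-2H-chromen-6-yl]methoxy}-4,6-bis(triisopropylsilyloxy)phenyl]ethan-1-one
Product: 14 (2S)-2-[2,2-dimethyl-8-(3-methylbut-2-en-1-yl)-2H-chromen-6-yl]-5,7-bis(triisopropylsilyloxy)-2,3-dihydro-4H-chromen-4-one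
Conditions: Rh2(PTTL)4 (dirhodium tetrakis[N-phthaloyl-tert-leucinate], 1 mol%) of the handedness required for (2S)-14, toluene, 0 °C, slow addition of 13 to 0.01 M; recrystallise or chiral SFC if ee is below 98%
Reagents that add atoms: none
Why: Proposed new method: loss of N2 gives a rhodium-bound α-keto carbene in which C3, normally the nucleophilic enolate carbon, is an electrophilic enolonium-type centre; it inserts with retention into one of the two enantiotopic benzylic ether C–H bonds (hydridic, activated by the ether oxygen and the para-alkoxyaryl ring) through a six-membered transition state inside the chiral carboxylate pocket, which forms the C2–C3 bond and sets C2 in one step; the closest known reactions are dirhodium prolinate-catalysed 1,6 C–H insertions of ortho-alkoxyaryl diazoketones to 2-substituted chroman-4-ones and phthaloyl-tert-leucinate-catalysed insertions into benzylic ether C–H bonds giving 2-aryl-dihydrobenzofurans; the main risk is oxonium ylide formation at the ether oxygen followed by 1,2-benzyl shift to a 2-benzylbenzofuranone, which the bulky carboxylate ligands, non-polar solvent and low temperature are chosen to disfavour, and the other ortho oxygen carries a hindered silyl group with no α C–H so it offers no competing site.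

**Step 9**
Reactants: 14 (2S)-2-[2,2-dimethyl-8-(3-methylbut-2-en-1-yl)-2H-chromen-6-yl]-5,7-bis(triisopropylsilyloxy)-2,3-dihydro-4H-chromen-4-one
Product: 15 (2S)-5,7-dihydroxy-2-[2,2-dimethyl-8-(3-methylbut-2-en-1-yl)-2H-chromen-6-yl]-2,3-dihydro-4H-chromen-4-one
Conditions: HF·pyridine, pyridine/THF, 0 °C to rt
Reagents that add atoms: none
Why: Fluoride-driven Si–O cleavage (desilylation) under buffered, mildly acidic conditions, so no phenoxide forms and the flavanone cannot racemise by retro-oxa-Michael ring opening; the alkenes survive.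

**Compound list**
1 | 4-hydroxybenzaldehyde | O=Cc1ccc(O)cc1 | starting material
2 | 1-bromo-3-methylbut-2-ene (prenyl bromide) | CC(C)=CCBr | starting material
3 | 4-hydroxy-3-(3-methylbut-2-en-1-yl)benzaldehyde | CC(C)=CCc1cc(C=O)ccc1O | intermediate
4 | 3-chloro-3-methylbut-1-yne | C#CC(C)(C)Cl | starting material
5 | 3-(3-methylbut-2-en-1-yl)-4-[(2-methylbut-3-yn-2-yl)oxy]benzaldehyde | CC(C)=CCc1cc(C=O)ccc1OC(C)(C)C#C | intermediate
6 | 4-hydroxy-3-(3-methylbuta-1,2-dien-1-yl)-5-(3-methylbut-2-en-1-yl)benzaldehyde (allenyl phenol) | CC(C)=CCc1cc(C=O)cc(C=C=C(C)C)c1O | intermediate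
7 | 2,2-dimethyl-8-(3-methylbut-2-en-1-yl)-2H-chromene-6-carbaldehyde | CC(C)=CCc1cc(C=O)cc2c1OC(C)(C)C=C2 | intermediate
8 | [2,2-dimethyl-8-(3-methylbut-2-en-1-yl)-2H-chromen-6-yl]methanol | CC(C)=CCc1cc(CO)cc2c1OC(C)(C)C=C2 | intermediate
9 | 1-(2,4,6-trihydroxyphenyl)ethan-1-one | CC(=O)c1c(O)cc(O)cc1O | starting material
10 | 1-[2-hydroxy-4,6-bis(triisopropylsilyloxy)phenyl]ethan-1-one | CC(=O)c1c(O)cc(O[Si](C(C)C)(C(C)C)C(C)C)cc1O[Si](C(C)C)(C(C)C)C(C)C | intermediate
11 | 1-[2-{[2,2-dimethyl-8-(3-methylbut-2-en-1-yl)-2H-chromen-6-yl]methoxy}-4,6-bis(triisopropylsilyloxy)phenyl]ethan-1-one | CC(=O)c1c(OCc2cc(CC=C(C)C)c3OC(C)(C)C=Cc3c2)cc(O[Si](C(C)C)(C(C)C)C(C)C)cc1O[Si](C(C)C)(C(C)C)C(C)C | intermediate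
12 | 1-[2-{[2,2-dimethyl-8-(3-methylbut-2-en-1-yl)-2H-chromen-6-yl]methoxy}-4,6-bis(triisopropylsilyloxy)phenyl]-4,4,4-trifluorobutane-1,3-dione | O=C(CC(=O)C(F)(F)F)c1c(OCc2cc(CC=C(C)C)c3OC(C)(C)C=Cc3c2)cc(O[Si](C(C)C)(C(C)C)C(C)C)cc1O[Si](C(C)C)(C(C)C)C(C)C | intermediate
13 | 2-diazo-1-[2-{[2,2-dimethyl-8-(3-methylbut-2-en-1-yl)-2H-chromen-6-yl]methoxy}-4,6-bis(triisopropylsilyloxy)phenyl]ethan-1-one | [N-]=[N+]=CC(=O)c1c(OCc2cc(CC=C(C)C)c3OC(C)(C)C=Cc3c2)cc(O[Si](C(C)C)(C(C)C)C(C)C)cc1O[Si](C(C)C)(C(C)C)C(C)C | intermediate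
14 | (2S)-2-[2,2-dimethyl-8-(3-methylbut-2-en-1-yl)-2H-chromen-6-yl]-5,7-bis(triisopropylsilyloxy)-2,3-dihydro-4H-chromen-4-one | CC(C)=CCc1cc([C@@H]2CC(=O)c3c(O[Si](C(C)C)(C(C)C)C(C)C)cc(O[Si](C(C)C)(C(C)C)C(C)C)cc3O2)cc2c1OC(C)(C)C=C2 | intermediate
15 | (2S)-5,7-dihydroxy-2-[2,2-dimethyl-8-(3-methylbut-2-en-1-yl)-2H-chromen-6-yl]-2,3-dihydro-4H-chromen-4-one | CC(C)=CCc1cc([C@@H]2CC(=O)c3c(O)cc(O)cc3O2)cc2c1OC(C)(C)C=C2 | target

**Totals**
Total step count: 9. Longest linear sequence: 8 (steps 1, 2, 3, 4, 6, 7, 8, 9); step 5 is the one-step side branch.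

**Three steps most likely to fail, with fallbacks**

Step 8 (enantioselective C–H insertion; risk of ylide-derived benzofuranone or insufficient ee). The fallback sets out from 10 (with 7) and comes back at 14. Ketone 10 and aldehyde 7 are condensed (pyrrolidine, EtOH, 50 °C) to the chalcone (E)-3-[2,2-dimethyl-8-(3-methylbut-2-en-1-yl)-2H-chromen-6-yl]-1-[2-hydroxy-4,6-bis(triisopropylsilyloxy)phenyl]prop-2-en-1-one F1. NaOAc in refluxing EtOH closes it by oxa-Michael addition to the racemic flavanone 2-[2,2-dimethyl-8-(3-methylbut-2-en-1-yl)-2H-chromen-6-yl]-5,7-bis(triisopropylsilyloxy)-2,3-dihydro-4H-chromen-4-one F2. Kinetic resolution by asymmetric transfer hydrogenation (RuCl(p-cymene)[(R,R)-TsDPEN], HCO2H/Et3N, EtOAc, rt, to about 55% conversion) reduces the 2R ketone to the cis alcohol (2R,4R)-2-[2,2-dimethyl-8-(3-methylbut-2-en-1-yl)-2H-chromen-6-yl]-5,7-bis(triisopropylsilyloxy)-3,4-dihydro-2H-chromen-4-ol F3 and leaves (2S)-14, which is separated by chromatography.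

Step 7 (diazo transfer on a hindered ketone next to a silyl ether; risk of silyl migration or incomplete trifluoroacetylation). The fallback sets out from 11 and comes back at 13. Ketone 11 is heated with N,N-dimethylformamide dimethyl acetal (toluene, 100 °C) to the enaminone (E)-3-(dimethylamino)-1-[2-{[2,2-dimethyl-8-(3-methylbut-2-en-1-yl)-2H-chromen-6-yl]methoxy}-4,6-bis(triisopropylsilyloxy)phenyl]prop-2-en-1-one F4. Treatment with 4-acetamidobenzenesulfonyl azide (MeCN, rt) gives 13 by azide cycloaddition and cycloreversion, with loss of the N-sulfonyl formamidine, so no strong base is needed.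

Step 1 (direct ortho C-prenylation; low yield and O-alkylation). The fallback sets out from 1 and comes back at 3. Aldehyde 1 is O-alkylated with chloride 4 (K2CO3, KI, CuI, acetone, 60 °C) to the propargyl ether 4-[(2-methylbut-3-yn-2-yl)oxy]benzaldehyde F5. Semi-hydrogenation (H2, Pd/CaCO3 poisoned with Pb(OAc)2, quinoline, EtOAc) gives the 1,1-dimethylallyl ether 4-[(2-methylbut-3-en-2-yl)oxy]benzaldehyde F6. Aromatic Claisen rearrangement (PhNEt2, 140 °C) then delivers the ortho-prenyl phenol 3.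

**Further compounds**
F1 | step 8 | (E)-3-[2,2-dimethyl-8-(3-methylbut-2-en-1-yl)-2H-chromen-6-yl]-1-[2-hydroxy-4,6-bis(triisopropylsilyloxy)phenyl]prop-2-en-1-one | CC(C)=CCc1cc(/C=C/C(=O)c2c(O)cc(O[Si](C(C)C)(C(C)C)C(C)C)cc2O[Si](C(C)C)(C(C)C)C(C)C)cc2c1OC(C)(C)C=C2
F2 | step 8 | racemic 2-[2,2-dimethyl-8-(3-methylbut-2-en-1-yl)-2H-chromen-6-yl]-5,7-bis(triisopropylsilyloxy)-2,3-dihydro-4H-chromen-4-one | CC(C)=CCc1cc(C2CC(=O)c3c(O[Si](C(C)C)(C(C)C)C(C)C)cc(O[Si](C(C)C)(C(C)C)C(C)C)cc3O2)cc2c1OC(C)(C)C=C2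
F3 | step 8 | (2R,4R)-2-[2,2-dimethyl-8-(3-methylbut-2-en-1-yl)-2H-chromen-6-yl]-5,7-bis(triisopropylsilyloxy)-3,4-dihydro-2H-chromen-4-ol | CC(C)=CCc1cc([C@H]2C[C@@H](O)c3c(O[Si](C(C)C)(C(C)C)C(C)C)cc(O[Si](C(C)C)(C(C)C)C(C)C)cc3O2)cc2c1OC(C)(C)C=C2
F4 | step 7 | (E)-3-(dimethylamino)-1-[2-{[2,2-dimethyl-8-(3-methylbut-2-en-1-yl)-2H-chromen-6-yl]methoxy}-4,6-bis(triisopropylsilyloxy)phenyl]prop-2-en-1-one | CN(C)/C=C/C(=O)c1c(OCc2cc(CC=C(C)C)c3OC(C)(C)C=Cc3c2)cc(O[Si](C(C)C)(C(C)C)C(C)C)cc1O[Si](C(C)C)(C(C)C)C(C)C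
F5 | step 1 | 4-[(2-methylbut-3-yn-2-yl)oxy]benzaldehyde | O=Cc1ccc(OC(C)(C)C#C)cc1
F6 | step 1 | 4-[(2-methylbut-3-en-2-yl)oxy]benzaldehyde | O=Cc1ccc(OC(C)(C)C=C)cc1
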